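The ratio of impurity to free enzyme charged in the green flask was 27.3%, and I began from it.

| flask | starting material | free enzyme | impurity | temperature | remark | time |
|---|---|---|---|---|---|---|
| green | 0.10 M | 5.5 × 10⁻⁴ mol% | 0.15 µM | 37 °C | the very flask that is asked about, followed so far |  |
| teal | 0.050 M | 5.5 × 10⁻⁴ mol% | 0.15 µM | 22 °C | run made earlier |  |
| flask | 0.10 M | 5.5 × 10⁻⁴ mol% | 0.15 µM | 37 °C |  | 80 min |

- green (time / min: target / %, starting material / %): 10.0: 12.3, 78.2; 20.0: 11.6, 77.8; 30.0: 11.9, 78.3; 40.0: 12.3, 77.6; 50.0: 11.9, 78.1; 60.0: 12.3, 77.6
- teal (time / min: target / %, starting material / %): 0.500: 1.4, 98.3; 1.00: 3.2, 97.3; 2.00: 5.0, 94.6; 3.00: 6.5, 91.9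

(standard deviation of a reading: 0.3 percentage points)

- maple: at 80 min raise the temperature by 10 K, then wait 2.5 h
- alder: change nothing and wait 2.5 h more
- larch: at 80 min take out 90% of the target then present, then wait 2.5 h
- birch: at 80 min add free enzyme, 100% of the amount charged, then wait 2.5 h

- target that was removed still counts
- additions bring no volume worth counting

- target, in percent of the starting material first charged, at 80 min
- the option that brings most further target ("none" if no option brings more than 2 percentage points) (maple / alder / larch / birch / none)
- target present, with what was taken out counted in, in percent of the starting material first charged, after larch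
- target present, with what was taken out counted in, in percent of the starting material first charged, after birch

In the green run, starting material held near 77.9% and target near 12.0% from the first reading on. I took that stop for dead enzyme, though these runs could not prove it. So I wrote the balance of the enzyme. Of 0.550 µM charged, impurity could spend 0.15 µM; it was the smaller charge, so it was the limiting reagent of the poisoning. I kept 0.400 µM as net enzyme, the free enzyme charged minus the impurity charged.

I assumed that net enzyme had made the target seen. In my reckoning a second charge met no impurity, so I counted its 0.550 µM as net enzyme. I expected 17 percentage points more target, or 28.6% after birch. I expected no gain from maple, alder or larch.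

The forecast gave 12% now, larch as best, 21.4% after larch and 12% after birch. Its ground was this: “The plateau therefore looks like equilibrium reached quickly”.

The flask gave 12.1%, and birch was best. Larch gave 12.1% and birch gave 22.0%, less than my figure. At 80.0 min the flask held free enzyme 0% of the catalyst charged and impurity 0% of its own charge. Spent catalyst A stood at 27.3% of the catalyst charged, close to the charged ratio, spent catalyst B at 71.8% and unfolded enzyme at 0.921%.

    free enzyme → unfolded enzyme (k = 1.04 × 10⁻⁴ s⁻¹, Ea = 206 kJ mol⁻¹)
    starting material + free enzyme → target + free enzyme, rate k2*[starting material]*[free enzyme]/(1 + ([starting material]/Km2)) (34.4 mM, k = 18500 M⁻¹ s⁻¹, Ea = 33.0 kJ mol⁻¹)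
    free enzyme + impurity → spent catalyst A (k = 6.11 × 10⁵ M⁻¹ s⁻¹, Ea = 15.0 kJ mol⁻¹)
    target + free enzyme ⇌ isomer of the product + free enzyme, rate k4*[free enzyme]*[target] forward; the back reaction follows from the equilibrium constant (K = 1.67, k = 46300 M⁻¹ s⁻¹, Ea = 21.0 kJ mol⁻¹, ΔH = −20.0 kJ mol⁻¹)
    free enzyme → spent catalyst B (k = 0.00811 s⁻¹, Ea = 86.0 kJ mol⁻¹)
    (constants at 37 °C)

A neighbouring flask, with the other charges and the time held, had 0.600 µM of impurity, more than the 0.550 µM of free enzyme charged. The same balance gave net enzyme −0.0500 µM, below zero. So I reckoned no turnover and a surplus of impurity, 8.33% of its own charge. In that neighbouring flask at 80.0 min, impurity stood at 13% of its charge, spent catalyst A at 95.0% and spent catalyst B at 4.94% of the catalyst charged, starting material at 98%, and target at 1.47%.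

The data were generated by integration on assumed constants; noise was put on by code.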